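**Assumption:** crystalline all-E (3R,3'R,6'R)-lutein from saponified marigold oleoresin is taken as a cheap bulk commercial starting material.

## Retrosynthetic overview

1. The target is lutein 1 with two extra hydroxyls on C5 and C6, both cis to the 3-OH, i.e. (3S,5S,6R,3'R,6'R); 3S is the same spatial arrangement as 3R in lutein, the letter changing only because C4 outranks C2 once C5 bears oxygen. All 40 carbons, both rings, the all-E chain and C3, C3', C6' therefore come with 1; no ring is built, so there is no ring-forming order.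
2. C5–O disconnection: hydroxyl-directed epoxidation of 1 with mCPBA 2 gives the syn-5,6-epoxide 3.
3. C6–O disconnection (key step, new): same-face oxygen delivery from pentafluorophenylboronic acid 4 to C6 of 3 gives the cis-fused 5,6-boronate 5.
4. B–C/B–O disconnection: hydroxide-induced protodeboronation of 5, through the cyclic hydrogen borate 6, releases the tetrol 7.

## Route

**Step 1**
Reactants: 1 (3R,3'R,6'R)-lutein; 2 mCPBA
Product: 3 (3S,5S,6R,3'R,6'R)-5,6-epoxy-5,6-dihydro-β,ε-carotene-3,3'-diol (syn-lutein 5,6-epoxide; oxirane oxygen cis to the 3-OH)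
Conditions: mCPBA (1.0 equiv), CH2Cl2, −30 → −10 °C, dark, Ar; cold quench with aq. NaHCO3/Na2S2O3; chromatography on Et3N-deactivated SiO2
Reagents that add atoms: mCPBA (3-chloroperoxybenzoic acid), O=C(OO)c1cccc(Cl)c1
Why: Prilezhaev epoxidation with Henbest-type hydroxyl direction: the twisted, tetrasubstituted C5=C6 bond is the most nucleophilic alkene of a β-end-group carotenoid (the chain alkenes are less substituted, the ε-ring alkene is trisubstituted and inductively deactivated by its allylic OH), and hydrogen bonding of the peracid to the homoallylic 3-OH in a non-coordinating solvent delivers oxygen to the face cis to that OH, setting C5 as S (and C6 as R for the moment); the syn preference is expected to be moderate, and the minor anti-epoxide is removed by chromatography.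

**Step 2**
Reactants: 3 syn-lutein 5,6-epoxide; 4 pentafluorophenylboronic acid
Product: 5 (3S,5S,6R,3'R,6'R)-5,6-dihydro-β,ε-carotene-3,5,6,3'-tetrol 5,6-(pentafluorophenyl)boronate (O5 and O6 joined through B–C6F5 in a cis-fused 1,3,2-dioxaborolane; 3-OH and 3'-OH free)
Conditions: C6F5B(OH)2 (1.2 equiv), 2,6-di-tert-butyl-4-methylpyridine (0.1 equiv), 4 Å molecular sieves, CH2Cl2, −40 → 0 °C, dark, Ar; chromatography on neutral Al2O3
Reagents that add atoms: pentafluorophenylboronic acid, OB(O)c1c(F)c(F)c(F)c(F)c1F
Why: Proposed new method: boronic-acid-templated same-face (SNi-type) opening of a polyenylic epoxide, in which the electron-poor trigonal boron binds the oxirane oxygen, the tertiary C6–O bond (conjugated to the nonaene, the same bond that ionises in the familiar 5,6→5,8 furanoid rearrangement) heterolyses, the C5 oxygen is thereby held as a ligand of a tetrahedral hydroxyborate and cannot reach C8, and a boron-bound OH tethered through C5–O–B collapses onto the C6 cation from the face the oxygen has just left to close the cis-fused five-membered dioxaborolane (then loss of water from boron), so C6 is set as R with net retention while the hindered pyridine suppresses proton-catalysed rearrangement; the closest known reaction types are boron-mediated aglycon delivery (boronic or borinic esters opening 1,2-anhydro sugars with same-face oxygen delivery to give 1,2-cis glycosides) and the acid-triggered C6–O ionisation of carotenoid 5,6-epoxides.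

**Step 3**
Reactants: 5 cis-5,6-(pentafluorophenyl)boronate
Product: 7 (3S,5S,6R,3'R,6'R)-5,6-dihydro-β,ε-carotene-3,5,6,3'-tetrol (5,6-dihydroxylutein; target), via cyclic 5,6-hydrogen borate 6 (not isolated)
Conditions: KOH (3 equiv), MeOH/THF/H2O 4:4:1, 0 °C → rt, dark, Ar; then pH 7 buffer (KH2PO4/K2HPO4), extraction, crystallisation
Reagents that add atoms: none
Why: Base-induced protodeboronation: hydroxide adds to boron, the ate complex expels the stabilised pentafluorophenyl anion (protonated to pentafluorobenzene), and the remaining cyclic hydrogen borate 6 is hydrolysed at its B–O bonds only, so no C–O bond is broken and all five stereocentres are untouched; the polyene tolerates KOH/MeOH as in a routine carotenoid saponification.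

## Compound list

1 | (3R,3'R,6'R)-lutein, all-E (3R,3'R,6'R)-β,ε-carotene-3,3'-diol | CC1=C[C@H](O)CC(C)(C)[C@H]1/C=C/C(C)=C/C=C/C(C)=C/C=C/C=C(C)/C=C/C=C(C)/C=C/C1=C(C)C[C@@H](O)CC1(C)C | starting material
2 | mCPBA (3-chloroperoxybenzoic acid) | O=C(OO)c1cccc(Cl)c1 | starting material
3 | (3S,5S,6R,3'R,6'R)-5,6-epoxy-5,6-dihydro-β,ε-carotene-3,3'-diol (syn-lutein 5,6-epoxide) | CC1=C[C@H](O)CC(C)(C)[C@H]1/C=C/C(C)=C/C=C/C(C)=C/C=C/C=C(C)/C=C/C=C(C)/C=C/[C@]12O[C@@]1(C)C[C@@H](O)CC2(C)C | intermediate
4 | pentafluorophenylboronic acid | OB(O)c1c(F)c(F)c(F)c(F)c1F | starting material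
5 | (3S,5S,6R,3'R,6'R)-5,6-dihydro-β,ε-carotene-3,5,6,3'-tetrol 5,6-(pentafluorophenyl)boronate | CC1=C[C@H](O)CC(C)(C)[C@H]1/C=C/C(C)=C/C=C/C(C)=C/C=C/C=C(C)/C=C/C=C(C)/C=C/[C@]12OB(c3c(F)c(F)c(F)c(F)c3F)O[C@@]1(C)C[C@@H](O)CC2(C)C | intermediate
6 | (3S,5S,6R,3'R,6'R)-5,6-dihydro-β,ε-carotene-3,5,6,3'-tetrol cyclic 5,6-hydrogen borate (2-hydroxy-1,3,2-dioxaborolane on C5/C6) | CC1=C[C@H](O)CC(C)(C)[C@H]1/C=C/C(C)=C/C=C/C(C)=C/C=C/C=C(C)/C=C/C=C(C)/C=C/[C@]12OB(O)O[C@@]1(C)C[C@@H](O)CC2(C)C | intermediate
7 | (3S,5S,6R,3'R,6'R)-5,6-dihydro-β,ε-carotene-3,5,6,3'-tetrol (5,6-dihydroxylutein) | CC1=C[C@H](O)CC(C)(C)[C@H]1/C=C/C(C)=C/C=C/C(C)=C/C=C/C=C(C)/C=C/C=C(C)/C=C/[C@@]1(O)C(C)(C)C[C@H](O)C[C@]1(C)O | target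

## Step count and risk

Total step count: 3. Longest linear sequence: 3 steps (1 → 3 → 5 → 7).

**Steps most likely to fail**

**Step 2 (the proposed new step).**
- Risks: the boron may not capture O5 before it attacks C8 (furanoid 5,8-epoxide); the cis 3-OH may trap the C6 cation (3,6-epoxide); the allylic 3'-OH may ionise under Lewis acid; the chain may undergo E/Z isomerisation.
- Fallback (known chemistry): it sets out from 3 and comes back to the route at 7. Epoxide 3 is hydrolysed with dilute aqueous H2SO4 (about 0.01 M) in THF at 0 °C in the dark. This is the known specific-acid opening of carotenoid 5,6-epoxides through the free C6 polyenyl cation, in which water adds to either face. It gives 7 together with its C6 epimer, the trans-diol (3S,5S,6S,3'R,6'R)-5,6-dihydro-β,ε-carotene-3,5,6,3'-tetrol F1, and rearranged furanoid material. Compound 7 is isolated by chromatography, in lower yield but without unknown chemistry.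

**Step 1.**
- Risks: the syn:anti ratio from hydrogen-bond direction may be too low; over-epoxidation (ε ring, chain); acid-triggered rearrangement of the product.
- Fallback: it sets out from 1 and comes back at 3, replacing hydrogen-bond direction by metal-alkoxide direction after masking the competing allylic alcohol. Lutein 1 is oxidised chemoselectively at the allylic 3'-OH with activated MnO2 in CH2Cl2 to (3R,6'R)-3-hydroxy-β,ε-caroten-3'-one F2. Its ε-ring alkene is now an electron-poor enone with no directing hydroxyl. VO(acac)2 (5 mol %), tBuOOH and 2,6-lutidine in CH2Cl2 then deliver oxygen from the coordinated homoallylic 3-OH to the cis face of C5=C6, giving (3S,5S,6R,6'R)-5,6-epoxy-3-hydroxy-5,6-dihydro-β,ε-caroten-3'-one F3. NaBH4 in MeOH/THF at 0 °C reduces the enone 1,2 to 3, and the co-formed 3'-epimer, (3S,5S,6R,3'S,6'R)-5,6-epoxy-5,6-dihydro-β,ε-carotene-3,3'-diol F4, is separated by chromatography.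

**Step 3.**
- Risks: slow attack of hydroxide on the hindered, pinacol-like boronate, or borate clinging to the cis-diol.
- Fallback: it sets out from 5 and comes back at 7, by transesterification instead of C–B cleavage. Boronate 5 is stirred with diethanolamine (1.5 equiv) in Et2O/THF at rt. The boron is transferred to the amino-diol as its N→B-chelated, poorly soluble ester, which is filtered off, and 7 stays in solution. No new route compound is formed.

## Further compounds

F1 | step 2 | (3S,5S,6S,3'R,6'R)-5,6-dihydro-β,ε-carotene-3,5,6,3'-tetrol (C6 epimer of 7, co-product) | CC1=C[C@H](O)CC(C)(C)[C@H]1/C=C/C(C)=C/C=C/C(C)=C/C=C/C=C(C)/C=C/C=C(C)/C=C/[C@]1(O)C(C)(C)C[C@H](O)C[C@]1(C)O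
F2 | step 1 | (3R,6'R)-3-hydroxy-β,ε-caroten-3'-one | CC1=CC(=O)CC(C)(C)[C@H]1/C=C/C(C)=C/C=C/C(C)=C/C=C/C=C(C)/C=C/C=C(C)/C=C/C1=C(C)C[C@@H](O)CC1(C)C
F3 | step 1 | (3S,5S,6R,6'R)-5,6-epoxy-3-hydroxy-5,6-dihydro-β,ε-caroten-3'-one | CC1=CC(=O)CC(C)(C)[C@H]1/C=C/C(C)=C/C=C/C(C)=C/C=C/C=C(C)/C=C/C=C(C)/C=C/[C@]12O[C@@]1(C)C[C@@H](O)CC2(C)C
F4 | step 1 | (3S,5S,6R,3'S,6'R)-5,6-epoxy-5,6-dihydro-β,ε-carotene-3,3'-diol (3'-epimer of 3, co-product) | CC1=C[C@@H](O)CC(C)(C)[C@H]1/C=C/C(C)=C/C=C/C(C)=C/C=C/C=C(C)/C=C/C=C(C)/C=C/[C@]12O[C@@]1(C)C[C@@H](O)CC2(C)C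
F0 | step 3 | none | none
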